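Both halves are the same trans-3-methyl-4-oxyisochroman-1-one, linked by the benzylic C4–O–C6′ ether. Everything rests on one monomer, the cis C4 tosylate 16. It is made from the achiral methyl (E)-propenylbenzoate 9: a chiral aryl-λ3-iodane delivers tosylate to benzylic C4, and the ester carbonyl oxygen then closes the lactone ring by displacing iodine at C3. This forms the O2–C3 bond and both stereocentres in one operation, exploiting the vicinal O2′–C3′(CH3)–C4′(O) array of the lactone ring of the 4′-hydroxy half, which its twin shares. Two SN2 inversions at C4 of 16, by acetate and by the C6′ phenol, give both trans rings and the ether.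

Key step: step 9

Remark on numbering: isochroman-1-one locants are used (C1 carbonyl, O2, C3 bearing methyl, C4 benzylic, C4a–C8a); primed locants denote the half with the free 4′-OH.

Assumption: by analogy with styrene dioxygenation, the (R,R)-bis(lactate) aryl-λ3-iodane is assumed to place the benzylic oxygen with S configuration, so the (S,S)-reagent 13 is specified for (4R)-16; if the sense is the reverse, the enantiomeric reagent from methyl (S)-lactate is used with no other change.

Step 1
Reactants: 1 methyl 3,5-dihydroxy-4-methoxybenzoate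
Product: 2 methyl 4-methoxy-3,5-bis(methoxymethoxy)benzoate
Conditions: NaH, MOMCl, DMF, 0 °C → rt
Reagents that add atoms: chloromethyl methyl ether (MOMCl), COCCl
Why: Williamson-type O-alkylation of both phenoxides gives the bis-MOM acetal, which masks the phenols against base, organolithium and the later iodane oxidant.

Step 2
Reactants: 2 methyl 4-methoxy-3,5-bis(methoxymethoxy)benzoate
Product: 3 [4-methoxy-3,5-bis(methoxymethoxy)phenyl]methanol
Conditions: LiAlH4, THF, 0 °C
Reagents that add atoms: none
Why: Hydride reduction of the ester should give the benzylic alcohol, the MOM acetals being inert to LiAlH4.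

Step 3
Reactants: 3 [4-methoxy-3,5-bis(methoxymethoxy)phenyl]methanol
Product: 4 4-methoxy-3,5-bis(methoxymethoxy)benzaldehyde
Conditions: MnO2, CH2Cl2, rt
Reagents that add atoms: none
Why: Heterogeneous MnO2 oxidation is selective for benzylic alcohols and stops at the aldehyde.

Step 4
Reactants: 4 4-methoxy-3,5-bis(methoxymethoxy)benzaldehyde
Product: 5 2-bromo-4-methoxy-3,5-bis(methoxymethoxy)benzaldehyde
Conditions: NBS, MeCN, 0 °C → rt
Reagents that add atoms: N-bromosuccinimide, BrN1C(=O)CCC1=O
Why: Electrophilic aromatic bromination should go to the only free ring position (C2 and C6 are equivalent), which is ortho to one OMOM group and para to the other, and the aldehyde disfavours a second bromination.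

Step 5
Reactants: 5 2-bromo-4-methoxy-3,5-bis(methoxymethoxy)benzaldehyde; 6 5-(ethylsulfonyl)-1-phenyl-1H-tetrazole
Product: 7 2-bromo-4-methoxy-3,5-bis(methoxymethoxy)-1-[(E)-prop-1-en-1-yl]benzene
Conditions: KN(SiMe3)2, DME, −60 °C → rt
Reagents that add atoms: none
Why: Julia–Kocienski olefination (sulfonyl carbanion addition, Smiles rearrangement, loss of SO2 and tetrazolate) should favour the conjugated E alkene, any minor Z isomer being removed by chromatography.

Step 6
Reactants: 7 2-bromo-4-methoxy-3,5-bis(methoxymethoxy)-1-[(E)-prop-1-en-1-yl]benzene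
Product: 9 methyl 3-methoxy-2,4-bis(methoxymethoxy)-6-[(E)-prop-1-en-1-yl]benzoate, via aryllithium 8 (not isolated)
Conditions: n-BuLi, THF, −78 °C; then ClCO2Me, −78 → 0 °C
Reagents that add atoms: methyl chloroformate, COC(Cl)=O
Why: Bromine–lithium exchange at −78 °C is faster than any reaction at the alkene, and the aryllithium is acylated by the chloroformate to the methyl benzoate.

Step 7
Reactants: 10 2-iodobenzene-1,3-diol (2-iodoresorcinol); 11 methyl (R)-lactate (2 equiv)
Product: 12 dimethyl (2S,2′S)-2,2′-[(2-iodo-1,3-phenylene)bis(oxy)]dipropanoate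
Conditions: methyl (R)-lactate (2.2 equiv in all), PPh3, DIAD, THF, 0 °C → rt
Reagents that add atoms: methyl (R)-lactate (the second equivalent of 11), C[C@@H](O)C(=O)OC
Why: Double Mitsunobu etherification, in which each of the two phenols takes up one molecule of the secondary alcohol 11, proceeds by SN2 inversion and so turns each (R)-lactate centre into an (S)-aryl ether.

Step 8
Reactants: 12 dimethyl (2S,2′S)-2,2′-[(2-iodo-1,3-phenylene)bis(oxy)]dipropanoate
Product: 13 dimethyl (2S,2′S)-2,2′-{[2-(diacetoxy-λ3-iodanyl)-1,3-phenylene]bis(oxy)}dipropanoate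
Conditions: CH3CO3H, AcOH, rt
Reagents that add atoms: peracetic acid, CC(=O)OO; acetic acid, CC(O)=O
Why: Peracid oxidation of the electron-rich aryl iodide in acetic acid is the standard preparation of a (diacetoxyiodo)arene.

Step 9
Reactants: 9 methyl 3-methoxy-2,4-bis(methoxymethoxy)-6-[(E)-prop-1-en-1-yl]benzoate; 13 dimethyl (2S,2′S)-2,2′-{[2-(diacetoxy-λ3-iodanyl)-1,3-phenylene]bis(oxy)}dipropanoate
Product: 16 (3R,4R)-7-methoxy-6,8-bis(methoxymethoxy)-3-methyl-1-oxoisochroman-4-yl 4-methylbenzenesulfonate (3,4-cis), via alkyl-λ3-iodane 14 (not isolated), via lactonium acetate 15 (not isolated)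
Conditions: TsOH·H2O, CH2Cl2, −78 → −40 °C
Reagents that add atoms: p-toluenesulfonic acid monohydrate, Cc1ccc(cc1)S(O)(=O)=O.O
Why: Ligand exchange of 13 with TsOH gives an acetoxy(tosyloxy)-λ3-iodane whose electrophilic trivalent iodine activates the E alkene of 9; tosylate opens the iodonium at benzylic C4 anti to iodine to give 14, the ester carbonyl oxygen then displaces the aryl-λ3-iodanyl nucleofuge at C3 with inversion to give lactonium ion 15, and acetate demethylates 15 to lactone 16. The closest known reaction type is the enantioselective endo-selective oxylactonization of ortho-alk-1-enylbenzoates with lactate-derived aryl-λ3-iodanes, a Koser-type tosyloxylation with intramolecular carboxyl capture. The lactone ring closes by O2–C3 bond formation in a 6-exo-tet SN2 displacement (the endo mode with respect to the former alkene). C4 (R) is set by the chiral iodane, which selects the alkene face that iodine occupies so that tosylate enters from the opposite face; C3 (R) follows from the E geometry through anti addition and then SN2 inversion, a net syn addition that gives the 3,4-cis product. The step needs six-membered (isochromanone) over five-membered (phthalide) closure, secured by the weakly nucleophilic methyl ester, which lets external tosylate take benzylic C4 first and leaves only C3 for the carbonyl oxygen; it also needs reaction at the alkene and not at the electron-rich ring, secured by the low temperature and the ring-deactivating ester.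

Step 10
Reactants: 16 (3R,4R)-7-methoxy-6,8-bis(methoxymethoxy)-3-methyl-1-oxoisochroman-4-yl 4-methylbenzenesulfonate
Product: 17 (3R,4S)-7-methoxy-6,8-bis(methoxymethoxy)-3-methyl-1-oxoisochroman-4-yl acetate (3,4-trans)
Conditions: CsOAc, 18-crown-6, toluene, 60 °C
Reagents that add atoms: cesium acetate, CC(=O)[O-].[Cs+]
Why: SN2 displacement of the benzylic tosylate by weakly basic acetate inverts C4 from R to S and so gives the trans acetate; ionisation at C4 is disfavoured by the ortho lactone carbonyl and by the 7-methoxy group being twisted out of conjugation by its two ortho neighbours.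

Step 11
Reactants: 17 (3R,4S)-7-methoxy-6,8-bis(methoxymethoxy)-3-methyl-1-oxoisochroman-4-yl acetate
Product: 18 (3R,4S)-4,6,8-trihydroxy-7-methoxy-3-methylisochroman-1-one
Conditions: HCl, MeOH, rt → 40 °C
Reagents that add atoms: none
Why: Acid-catalysed acetal exchange with methanol removes both MOM groups and acid-catalysed transesterification removes the acetate, with no bond to C3 or C4 broken.

Step 12
Reactants: 18 (3R,4S)-4,6,8-trihydroxy-7-methoxy-3-methylisochroman-1-one; 16 (3R,4R)-7-methoxy-6,8-bis(methoxymethoxy)-3-methyl-1-oxoisochroman-4-yl 4-methylbenzenesulfonate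
Product: 19 (3R,4S)-4-{[(3R,4S)-4,8-dihydroxy-7-methoxy-3-methyl-1-oxoisochroman-6-yl]oxy}-7-methoxy-6,8-bis(methoxymethoxy)-3-methylisochroman-1-one
Conditions: Cs2CO3 (1 equiv), DMF, 0 °C → rt
Reagents that add atoms: none
Why: Williamson etherification: the carbonate should deprotonate only the most acidic 6′-OH of 18 (para to the lactone carbonyl; 8′-OH is chelated, 4′-OH is an alcohol), and this phenoxide displaces the tosylate of 16 by SN2 with inversion (4R → 4S), giving the trans C4–O–C6′ ether.

Step 13
Reactants: 19 (3R,4S)-4-{[(3R,4S)-4,8-dihydroxy-7-methoxy-3-methyl-1-oxoisochroman-6-yl]oxy}-7-methoxy-6,8-bis(methoxymethoxy)-3-methylisochroman-1-one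
Product: 20 (3R,4S)-4-{[(3R,4S)-4,8-dihydroxy-7-methoxy-3-methyl-1-oxoisochroman-6-yl]oxy}-6,8-dihydroxy-7-methoxy-3-methylisochroman-1-one (target)
Conditions: HCl, MeOH/THF, rt
Reagents that add atoms: none
Why: Acid-catalysed acetal cleavage frees the 6- and 8-OH groups, while the benzylic aryl ether should not ionise because a C4 cation is destabilised by the ortho lactone carbonyl.

Compound list
1 | methyl 3,5-dihydroxy-4-methoxybenzoate | COC(=O)c1cc(O)c(OC)c(O)c1 | starting material
2 | methyl 4-methoxy-3,5-bis(methoxymethoxy)benzoate | COC(=O)c1cc(OCOC)c(OC)c(OCOC)c1 | intermediate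
3 | [4-methoxy-3,5-bis(methoxymethoxy)phenyl]methanol | OCc1cc(OCOC)c(OC)c(OCOC)c1 | intermediate
4 | 4-methoxy-3,5-bis(methoxymethoxy)benzaldehyde | O=Cc1cc(OCOC)c(OC)c(OCOC)c1 | intermediate
5 | 2-bromo-4-methoxy-3,5-bis(methoxymethoxy)benzaldehyde | O=Cc1cc(OCOC)c(OC)c(OCOC)c1Br | intermediate
6 | 5-(ethylsulfonyl)-1-phenyl-1H-tetrazole | CCS(=O)(=O)c1nnnn1-c1ccccc1 | starting material
7 | 2-bromo-4-methoxy-3,5-bis(methoxymethoxy)-1-[(E)-prop-1-en-1-yl]benzene | C/C=C/c1cc(OCOC)c(OC)c(OCOC)c1Br | intermediate
8 | {3-methoxy-2,4-bis(methoxymethoxy)-6-[(E)-prop-1-en-1-yl]phenyl}lithium | [Li]c1c(OCOC)c(OC)c(OCOC)cc1/C=C/C | intermediate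
9 | methyl 3-methoxy-2,4-bis(methoxymethoxy)-6-[(E)-prop-1-en-1-yl]benzoate | COC(=O)c1c(OCOC)c(OC)c(OCOC)cc1/C=C/C | intermediate
10 | 2-iodobenzene-1,3-diol | Oc1cccc(O)c1I | starting material
11 | methyl (R)-lactate | C[C@@H](O)C(=O)OC | starting material
12 | dimethyl (2S,2′S)-2,2′-[(2-iodo-1,3-phenylene)bis(oxy)]dipropanoate | COC(=O)[C@H](C)Oc1cccc(O[C@@H](C)C(=O)OC)c1I | intermediate
13 | dimethyl (2S,2′S)-2,2′-{[2-(diacetoxy-λ3-iodanyl)-1,3-phenylene]bis(oxy)}dipropanoate | COC(=O)[C@H](C)Oc1cccc(O[C@@H](C)C(=O)OC)c1I(OC(C)=O)OC(C)=O | intermediate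
14 | methyl 6-[(1R,2S)-2-{acetoxy[2,6-bis({[(2S)-1-methoxy-1-oxopropan-2-yl]oxy})phenyl]-λ3-iodanyl}-1-(tosyloxy)propyl]-3-methoxy-2,4-bis(methoxymethoxy)benzoate | COC(=O)c1c(OCOC)c(OC)c(OCOC)cc1[C@@H](OS(=O)(=O)c1ccc(C)cc1)[C@H](C)I(OC(C)=O)c1c(O[C@@H](C)C(=O)OC)cccc1O[C@@H](C)C(=O)OC | intermediate
15 | (3R,4R)-1,7-dimethoxy-6,8-bis(methoxymethoxy)-3-methyl-4-(tosyloxy)-3,4-dihydroisochromenylium acetate (O-methyl lactonium ion) | COC1=[O+][C@H](C)[C@H](OS(=O)(=O)c2ccc(C)cc2)c2cc(OCOC)c(OC)c(OCOC)c12.CC(=O)[O-] | intermediate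
16 | (3R,4R)-7-methoxy-6,8-bis(methoxymethoxy)-3-methyl-1-oxoisochroman-4-yl 4-methylbenzenesulfonate | COCOc1cc2c(c(OCOC)c1OC)C(=O)O[C@H](C)[C@@H]2OS(=O)(=O)c1ccc(C)cc1 | intermediate
17 | (3R,4S)-7-methoxy-6,8-bis(methoxymethoxy)-3-methyl-1-oxoisochroman-4-yl acetate | COCOc1cc2c(c(OCOC)c1OC)C(=O)O[C@H](C)[C@H]2OC(C)=O | intermediate
18 | (3R,4S)-4,6,8-trihydroxy-7-methoxy-3-methylisochroman-1-one | COc1c(O)cc2c(c1O)C(=O)O[C@H](C)[C@H]2O | intermediate
19 | (3R,4S)-4-{[(3R,4S)-4,8-dihydroxy-7-methoxy-3-methyl-1-oxoisochroman-6-yl]oxy}-7-methoxy-6,8-bis(methoxymethoxy)-3-methylisochroman-1-one | COCOc1cc2c(c(OCOC)c1OC)C(=O)O[C@H](C)[C@H]2Oc1cc2c(c(O)c1OC)C(=O)O[C@H](C)[C@H]2O | intermediate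
20 | (3R,4S)-4-{[(3R,4S)-4,8-dihydroxy-7-methoxy-3-methyl-1-oxoisochroman-6-yl]oxy}-6,8-dihydroxy-7-methoxy-3-methylisochroman-1-one | COc1c(O)cc2c(c1O)C(=O)O[C@H](C)[C@H]2Oc1cc2c(c(O)c1OC)C(=O)O[C@H](C)[C@H]2O | target

Total step count: 13. Longest linear sequence: 11 steps (steps 1–6 and 9–13); steps 7–8 are the side branch to iodane 13.

Steps most likely to fail

Step 9. What may go wrong: loss of facial or syn selectivity through ionisation at C4, acid-induced loss of a MOM acetal under TsOH, or competing oxidation of the electron-rich ring. The fallback sets out from 9 and comes back at 16. In it the oxidative step only has to deliver a labile ester, and the leaving group is made afterwards by sulfonylation of an alcohol. Treatment of 9 with iodane 13 and CF3CO2H in CH2Cl2 at −78 °C (trifluoroacetoxylactonization, same O2–C3 closure) should give the cis trifluoroacetate, (3R,4R)-7-methoxy-6,8-bis(methoxymethoxy)-3-methyl-1-oxoisochroman-4-yl trifluoroacetate F1. Aqueous NaHCO3/MeOH work-up should cleave it to the cis alcohol, (3R,4R)-4-hydroxy-7-methoxy-6,8-bis(methoxymethoxy)-3-methylisochroman-1-one F2. Ts2O, pyridine and 4-(dimethylamino)pyridine in CH2Cl2 at 0 °C then give 16.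

Step 12. What may go wrong: E2 elimination across C3–C4 of 16 (the C3–H is anti to the tosylate) to the 3-methylisocoumarin in place of substitution, or base-induced ring contraction of the 4′-hydroxy lactone of 18. The fallback sets out from 9 and 18 and comes back at 19. The ether is made by epoxide opening instead of sulfonate displacement. Epoxidation of 9 with 1,2:4,5-di-O-isopropylidene-β-D-erythro-2,3-hexodiulo-2,6-pyranose (the D-fructose-derived Shi ketone), KHSO5, K2CO3 and Bu4NHSO4 in MeCN/aqueous buffer at 0 °C should give methyl 3-methoxy-2,4-bis(methoxymethoxy)-6-[(2R,3R)-3-methyloxiran-2-yl]benzoate F3. With 18 and Cs2CO3 in DMF at 50 °C, the 6′-phenoxide should open F3 at benzylic C4 with inversion, and the C3 alkoxide then closes the lactone onto the methyl ester to give 19.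

Step 10. What may go wrong: the same E2 elimination to the isocoumarin competing with SN2 attack by acetate. The fallback sets out from 9 and comes back at 18. Inversion is done at an alcohol instead of at a sulfonate. The cis alcohol F2 is made from 9 through F1 as described for step 9. Mitsunobu reaction of F2 with HCO2H, PPh3 and DIAD in THF at 0 °C should give the trans formate, (3R,4S)-7-methoxy-6,8-bis(methoxymethoxy)-3-methyl-1-oxoisochroman-4-yl formate F4. The conditions of step 11 (HCl, MeOH) then remove the formate and both MOM groups to give 18.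

Further compounds
F1 | step 9 | (3R,4R)-7-methoxy-6,8-bis(methoxymethoxy)-3-methyl-1-oxoisochroman-4-yl trifluoroacetate | COCOc1cc2c(c(OCOC)c1OC)C(=O)O[C@H](C)[C@@H]2OC(=O)C(F)(F)F
F2 | step 9 | (3R,4R)-4-hydroxy-7-methoxy-6,8-bis(methoxymethoxy)-3-methylisochroman-1-one | COCOc1cc2c(c(OCOC)c1OC)C(=O)O[C@H](C)[C@@H]2O
F3 | step 12 | methyl 3-methoxy-2,4-bis(methoxymethoxy)-6-[(2R,3R)-3-methyloxiran-2-yl]benzoate | COC(=O)c1c(OCOC)c(OC)c(OCOC)cc1[C@H]1O[C@@H]1C
F4 | step 10 | (3R,4S)-7-methoxy-6,8-bis(methoxymethoxy)-3-methyl-1-oxoisochroman-4-yl formate | COCOc1cc2c(c(OCOC)c1OC)C(=O)O[C@H](C)[C@H]2OC=O
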